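**Strategy.** The bicyclic core (furo[3,4-c]furan-1-one numbering; lactone ring A: C1, O2, C3, C3a, C6a; tetrahydrofuran ring B: C3a, C4, O5, C6, C6a) is read as formaldehyde added across a styrene: C4 is an acetal-level carbon on O5, C3a its alkene partner and C3 a benzylic carbon holding the lactone oxygen. An Evans syn-aldol reaction sets C6 and C6a in an open-chain β-hydroxy acid carrying an (E)-styryl group. In one operation its methylene acylal (a 1,3-dioxan-4-one) ionises to an oxocarbenium ion; Prins cyclisation forms the C3a–C4 bond and ring B, and the carboxyl group traps the benzylic cation to close ring A, creating C3a and C3. Hydrogenolysis of three benzyl ethers ends the route.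

Key step: step 5

Assumption: paraformaldehyde is counted as monomeric CH2O in the balance of step 5, and the atom labels used below follow the furo[3,4-c]furan-1-one numbering of the product.

Step 1
Reactants: 1 4-(benzyloxy)-3-methoxybenzaldehyde; 2 (2-carboxyethyl)triphenylphosphonium bromide
Product: 4 (E)-4-[4-(benzyloxy)-3-methoxyphenyl]but-3-enoic acid, via phosphonium ylide 3 (not isolated)
Conditions: NaN(SiMe3)2 (2.1 equiv), THF, 0 °C; then 1, 0 °C to rt; 1 M HCl; recrystallisation
Reagents that add atoms: none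
Why: The Wittig reaction of the carboxylate-bearing ylide with an aryl aldehyde should give the β,γ-unsaturated acid mainly as the E-isomer (no stereocentre is formed), the carboxylate keeping the double bond out of conjugation and crystallisation removing the Z-isomer.

Step 2
Reactants: 4 (E)-4-[4-(benzyloxy)-3-methoxyphenyl]but-3-enoic acid; 5 (S)-4-benzyloxazolidin-2-one
Product: 7 (S)-4-benzyl-3-{(E)-4-[4-(benzyloxy)-3-methoxyphenyl]but-3-enoyl}oxazolidin-2-one, via mixed pivalic anhydride 6 (not isolated)
Conditions: t-BuCOCl, Et3N, THF, −20 °C; then 5, LiCl, −20 °C to rt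
Reagents that add atoms: none
Why: In this mixed-anhydride N-acylation the LiCl-activated oxazolidinone should attack the less hindered acyl carbon of 6, and the weak amine base should leave the β,γ-double bond and the auxiliary stereocentre untouched.

Step 3
Reactants: 7 (S)-4-benzyl-3-{(E)-4-[4-(benzyloxy)-3-methoxyphenyl]but-3-enoyl}oxazolidin-2-one; 8 3,4-bis(benzyloxy)benzaldehyde
Product: 10 (S)-4-benzyl-3-[(2S,3S)-3-[3,4-bis(benzyloxy)phenyl]-2-{(E)-2-[4-(benzyloxy)-3-methoxyphenyl]ethenyl}-3-hydroxypropanoyl]oxazolidin-2-one, via boron dienolate 9 (not isolated)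
Conditions: Bu2BOTf (1.2 equiv), iPr2NEt (1.4 equiv), CH2Cl2, −78 to 0 °C; then 8, −78 to 0 °C; pH 7 buffer/MeOH, 30% H2O2, 0 °C
Reagents that add atoms: none
Why: In the Evans syn-aldol reaction the Z(O)-boron dienolate 9 should react at its α-carbon through a closed chair-like transition state on the face opposite the benzyl group of the auxiliary, which sets both new stereocentres (2S,3S) in a syn relation.

Step 4
Reactants: 10 (S)-4-benzyl-3-[(2S,3S)-3-[3,4-bis(benzyloxy)phenyl]-2-{(E)-2-[4-(benzyloxy)-3-methoxyphenyl]ethenyl}-3-hydroxypropanoyl]oxazolidin-2-one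
Product: 12 (2S,3S)-3-[3,4-bis(benzyloxy)phenyl]-2-{(E)-2-[4-(benzyloxy)-3-methoxyphenyl]ethenyl}-3-hydroxypropanoic acid, via lithium peroxycarboxylate 11 (not isolated)
Conditions: LiOH, 30% H2O2, THF/H2O (3:1), 0 °C; aq. Na2SO3; 1 M HCl to pH 3 at 0 °C
Reagents that add atoms: hydrogen peroxide (as LiOOH), OO
Why: In this hydroperoxide-mediated imide hydrolysis LiOOH should attack the exocyclic carbonyl selectively and sulfite reduces the peroxy acid, while 0 °C and a short reaction time should prevent retro-aldol cleavage and epimerisation at the doubly activated α-carbon.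

Step 5
Reactants: 12 (2S,3S)-3-[3,4-bis(benzyloxy)phenyl]-2-{(E)-2-[4-(benzyloxy)-3-methoxyphenyl]ethenyl}-3-hydroxypropanoic acid
Product: 15 (3S,3aR,6S,6aS)-3-[4-(benzyloxy)-3-methoxyphenyl]-6-[3,4-bis(benzyloxy)phenyl]tetrahydro-1H,3H-furo[3,4-c]furan-1-one, via bis(trimethylsilyl) derivative 13 (not isolated), via 1,3-dioxan-4-one 14 (not isolated)
Conditions: Et3N (2.0 equiv), Me3SiOTf (2.3 equiv), CH2Cl2, −78 to −40 °C; then (CH2O)n (3 equiv), 0.01 M, −78 to −20 °C; pyridine, aq. NaHCO3
Reagents that add atoms: paraformaldehyde (formaldehyde unit), C=O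
Why: Silyl triflate-catalysed acetalisation of 13 with formaldehyde gives the methylene acylal 14, whose reversible ionisation at the acetal carbon by the residual Me3SiOTf unmasks an oxocarbenium ion (CH2=O+) on O5; the styrene carbon C3a attacks it and the 4-benzyloxybenzyl cation formed at C3 is captured by the silyl ester oxygen with return of Me3SiOTf. The closest known reaction type is the Prins cyclisation of styrenyl homoallylic acetals that closes tetrahydrofurans through a benzylic cation, ended here by a carboxyl group and run as a ring contraction of a 1,3-dioxan-4-one. Ring B closes in a five-membered mode with the alkene exocyclic (5-exo with respect to the alkene, endo with respect to the C=O+ bond), and ring A closes by 5-exo-trig attack of oxygen on the benzylic cation. C3a is controlled by C6a, because only the cation whose benzylic carbon is cis to the carboxyl group can close the cis-fused lactone, while the trans cation should return by retro-Prins (Grob-type) fragmentation and re-enter; C3 is set by capture of the planar cation with the aryl group turned to the convex face, the same outcome as anti addition across the E-alkene, and C6 and C6a come unchanged from the aldol step. The step needs attack through C3a and not through C3 (six-membered ring or 2-oxonia-Cope shift), which the 4-benzyloxy group secures by placing the positive charge at C3. It also needs ionisation at the acetal carbon and not at the benzylic C6–O bond, which the low temperature and the small amount of free silyl triflate should secure.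

Step 6
Reactants: 15 (3S,3aR,6S,6aS)-3-[4-(benzyloxy)-3-methoxyphenyl]-6-[3,4-bis(benzyloxy)phenyl]tetrahydro-1H,3H-furo[3,4-c]furan-1-one
Product: 16 (3S,3aR,6S,6aS)-6-(3,4-dihydroxyphenyl)-3-(4-hydroxy-3-methoxyphenyl)tetrahydro-1H,3H-furo[3,4-c]furan-1-one
Conditions: H2 (1 atm), 10% Pd/C, EtOAc, rt, stopped as soon as the three aryl benzyl ethers are cleaved
Reagents that add atoms: none
Why: Catalytic hydrogenolysis should cleave the three aryl benzyl ethers much faster than the hindered secondary benzylic C–O bonds of rings A and B in a neutral aprotic solvent, and no stereocentre is touched.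

**Compound list**

1 | 4-(benzyloxy)-3-methoxybenzaldehyde | COc1cc(C=O)ccc1OCc1ccccc1 | starting material
2 | (2-carboxyethyl)triphenylphosphonium bromide | OC(=O)CC[P+](c1ccccc1)(c1ccccc1)c1ccccc1.[Br-] | starting material
3 | sodium 3-(triphenyl-λ5-phosphanylidene)propanoate (ylide, not isolated) | [Na+].[O-]C(=O)CC=P(c1ccccc1)(c1ccccc1)c1ccccc1 | intermediate
4 | (E)-4-[4-(benzyloxy)-3-methoxyphenyl]but-3-enoic acid | OC(=O)C/C=C/c1ccc(OCc2ccccc2)c(OC)c1 | intermediate
5 | (S)-4-benzyloxazolidin-2-one | O=C1N[C@@H](Cc2ccccc2)CO1 | starting material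
6 | (E)-4-[4-(benzyloxy)-3-methoxyphenyl]but-3-enoic pivalic anhydride (not isolated) | CC(C)(C)C(=O)OC(=O)C/C=C/c1ccc(OCc2ccccc2)c(OC)c1 | intermediate
7 | (S)-4-benzyl-3-{(E)-4-[4-(benzyloxy)-3-methoxyphenyl]but-3-enoyl}oxazolidin-2-one | O=C(C/C=C/c1ccc(OCc2ccccc2)c(OC)c1)N1[C@@H](Cc2ccccc2)COC1=O | intermediate
8 | 3,4-bis(benzyloxy)benzaldehyde | O=Cc1ccc(OCc2ccccc2)c(OCc2ccccc2)c1 | starting material
9 | (S)-4-benzyl-3-{(1Z,3E)-4-[4-(benzyloxy)-3-methoxyphenyl]-1-[(dibutylboranyl)oxy]buta-1,3-dien-1-yl}oxazolidin-2-one (not isolated) | CCCCB(CCCC)O/C(=C\C=C\c1ccc(OCc2ccccc2)c(OC)c1)N1[C@@H](Cc2ccccc2)COC1=O | intermediate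
10 | (S)-4-benzyl-3-[(2S,3S)-3-[3,4-bis(benzyloxy)phenyl]-2-{(E)-2-[4-(benzyloxy)-3-methoxyphenyl]ethenyl}-3-hydroxypropanoyl]oxazolidin-2-one | O=C([C@H]([C@H](O)c1ccc(OCc2ccccc2)c(OCc2ccccc2)c1)/C=C/c1ccc(OCc2ccccc2)c(OC)c1)N1[C@@H](Cc2ccccc2)COC1=O | intermediate
11 | lithium (2S,3S)-3-[3,4-bis(benzyloxy)phenyl]-2-{(E)-2-[4-(benzyloxy)-3-methoxyphenyl]ethenyl}-3-hydroxypropaneperoxoate (not isolated) | [Li+].[O-]OC(=O)[C@H]([C@H](O)c1ccc(OCc2ccccc2)c(OCc2ccccc2)c1)/C=C/c1ccc(OCc2ccccc2)c(OC)c1 | intermediate
12 | (2S,3S)-3-[3,4-bis(benzyloxy)phenyl]-2-{(E)-2-[4-(benzyloxy)-3-methoxyphenyl]ethenyl}-3-hydroxypropanoic acid | OC(=O)[C@H]([C@H](O)c1ccc(OCc2ccccc2)c(OCc2ccccc2)c1)/C=C/c1ccc(OCc2ccccc2)c(OC)c1 | intermediate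
13 | trimethylsilyl (2S,3S)-3-[3,4-bis(benzyloxy)phenyl]-2-{(E)-2-[4-(benzyloxy)-3-methoxyphenyl]ethenyl}-3-[(trimethylsilyl)oxy]propanoate (not isolated) | C[Si](C)(C)OC(=O)[C@H]([C@H](O[Si](C)(C)C)c1ccc(OCc2ccccc2)c(OCc2ccccc2)c1)/C=C/c1ccc(OCc2ccccc2)c(OC)c1 | intermediate
14 | (5S,6S)-6-[3,4-bis(benzyloxy)phenyl]-5-{(E)-2-[4-(benzyloxy)-3-methoxyphenyl]ethenyl}-1,3-dioxan-4-one (cis, not isolated) | O=C1OCO[C@H](c2ccc(OCc3ccccc3)c(OCc3ccccc3)c2)[C@@H]1/C=C/c1ccc(OCc2ccccc2)c(OC)c1 | intermediate
15 | (3S,3aR,6S,6aS)-3-[4-(benzyloxy)-3-methoxyphenyl]-6-[3,4-bis(benzyloxy)phenyl]tetrahydro-1H,3H-furo[3,4-c]furan-1-one | COc1cc([C@H]2OC(=O)[C@H]3[C@@H]2CO[C@@H]3c2ccc(OCc4ccccc4)c(OCc4ccccc4)c2)ccc1OCc1ccccc1 | intermediate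
16 | (3S,3aR,6S,6aS)-6-(3,4-dihydroxyphenyl)-3-(4-hydroxy-3-methoxyphenyl)tetrahydro-1H,3H-furo[3,4-c]furan-1-one | COc1cc([C@H]2OC(=O)[C@H]3[C@@H]2CO[C@@H]3c2ccc(O)c(O)c2)ccc1O | target

**Step count.** Total: 6 steps. Longest linear sequence: 6 steps (1 → 4 → 7 → 10 → 12 → 15 → 16).

**Steps most likely to fail**

Step 5. Ionisation of the catechol-bearing benzylic C6–O bond (loss of formaldehyde or decarboxylative fragmentation) may outrun ring closure, or the cation formed with the wrong orientation at C3a may be lost by elimination instead of returning; prolonged exposure to acid may also erode the exo orientation at C3. The fallback sets out from 10 and comes back at 15. Transamidation of 10 with AlMe3 and MeONHMe·HCl would give the Weinreb amide F1, and its hydroxyl would be converted with Me2S and dibenzoyl peroxide in MeCN into the methylthiomethyl ether F2. S-Methylation of F2 with MeOTf in the presence of 2,6-di-tert-butyl-4-methylpyridine would then release the same oxocarbenium ion from an isolated O,S-acetal in a buffered medium free of Lewis acid. The more nucleophilic amide oxygen would capture the benzylic cation, and aqueous hydrolysis of the iminium ether should deliver 15.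

Step 6. Over-reduction may occur: once the phenols are free, hydrogenolysis of the benzylic C–O bonds of rings A and B may compete and open the core. The fallback sets out from 15 and reaches 16 directly: debenzylation by BCl3 with pentamethylbenzene as cation scavenger in CH2Cl2 at −78 °C, which uses no hydrogen and makes no new compound (F0).

Step 3. Enolisation may be incomplete, the dienolate may react through its γ-carbon or drift into conjugation, and the electron-rich aldehyde may add sluggishly, so that regio- and diastereocontrol are eroded. The fallback sets out from 5 and comes back at 10. N-Acylation of 5 with (E)-but-2-enoyl chloride (n-BuLi, THF, −78 °C) would give the crotonyl imide F3. Its deconjugative Evans syn-aldol reaction with 8 (Bu2BOTf, Et3N) would give the α-vinyl adduct F4. Cross-metathesis of F4 with 4-(benzyloxy)-3-methoxystyrene F5 (from 1 by Wittig methylenation with Ph3P=CH2), under the second-generation Grubbs catalyst, should install the E-styryl group and give 10.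

**Further compounds**

F1 | step 5 | (2S,3S)-3-[3,4-bis(benzyloxy)phenyl]-2-{(E)-2-[4-(benzyloxy)-3-methoxyphenyl]ethenyl}-3-hydroxy-N-methoxy-N-methylpropanamide | CON(C)C(=O)[C@H]([C@H](O)c1ccc(OCc2ccccc2)c(OCc2ccccc2)c1)/C=C/c1ccc(OCc2ccccc2)c(OC)c1
F2 | step 5 | (2S,3S)-3-[3,4-bis(benzyloxy)phenyl]-2-{(E)-2-[4-(benzyloxy)-3-methoxyphenyl]ethenyl}-N-methoxy-N-methyl-3-[(methylsulfanyl)methoxy]propanamide | CON(C)C(=O)[C@H]([C@H](OCSC)c1ccc(OCc2ccccc2)c(OCc2ccccc2)c1)/C=C/c1ccc(OCc2ccccc2)c(OC)c1
F0 | step 6 | none | none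
F3 | step 3 | (S)-4-benzyl-3-[(E)-but-2-enoyl]oxazolidin-2-one | C/C=C/C(=O)N1[C@@H](Cc2ccccc2)COC1=O
F4 | step 3 | (S)-4-benzyl-3-{(2S,3S)-3-[3,4-bis(benzyloxy)phenyl]-2-ethenyl-3-hydroxypropanoyl}oxazolidin-2-one | O=C([C@H]([C@H](O)c1ccc(OCc2ccccc2)c(OCc2ccccc2)c1)C=C)N1[C@@H](Cc2ccccc2)COC1=O
F5 | step 3 | 1-(benzyloxy)-4-ethenyl-2-methoxybenzene | C=Cc1ccc(OCc2ccccc2)c(OC)c1
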